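**Retrosynthetic overview**
- The whole C18 chain, nitrile included, is bought as oleonitrile 1; the pyrrole ring is bought intact as tert-butyl 2-bromo-1H-pyrrole-1-carboxylate 2, so no ring is formed in the route.
- Key disconnection, C18(sp3)–C2(pyrrole): a proposed chain-walking nickel hydride hydroarylation joins the methyl terminus of 1 to 2 and gives 3.
- N–Boc cleavage of 3 gives the free 2-alkylpyrrole 4.
- C5–CHO bond last: Vilsmeier–Haack formylation of 4 (through iminium chloride 5) gives the target 6.

Assumption: the target 6 (seventeen CH2 groups between ring and nitrile carbon) has no stereocentre or stereogenic double bond, so it is a single achiral compound and no enantiocontrol is needed; 1 is taken as the homologue-pure (≥99% C18) commercial grade.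

**Route**

Step 1
Reactants: 1 oleonitrile [(9Z)-octadec-9-enenitrile]; 2 tert-butyl 2-bromo-1H-pyrrole-1-carboxylate
Product: 3 tert-butyl 2-(17-cyanoheptadecyl)-1H-pyrrole-1-carboxylate
Conditions: NiI2 (10 mol%), bathocuproine (12 mol%), (EtO)2MeSiH (2.5 equiv), KF (2.5 equiv), 1 (2 equiv), THF/DMA 2:1, 35 °C, 24 h
Reagents that add atoms: none
Why: Proposed new method: a terminal-selective chain-walking reductive hydroheteroarylation, in which the bathocuproine-ligated nickel hydride (from NiI2, silane and fluoride) adds across C9=C10 of 1 and, because the 2,9-dimethylphenanthroline pocket makes β-hydride elimination/re-insertion much faster than C–C coupling at any crowded secondary alkylnickel, migrates nine positions to the unhindered primary C18–nickel species, which undergoes oxidative addition of the C–Br bond of 2 at monovalent nickel and C(sp3)–C(sp2) reductive elimination from trivalent nickel (Ni–Br returns to Ni–H through KF/silane); the closest known reaction type is nickel hydride-catalysed migratory (remote) hydroarylation of alkenes with aryl halides together with the isomerising terminal functionalisation of oleic acid derivatives, neither shown for a nine-carbon walk to the methyl end of a fatty nitrile nor for a 2-bromopyrrole electrophile.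

Step 2
Reactants: 3 tert-butyl 2-(17-cyanoheptadecyl)-1H-pyrrole-1-carboxylate
Product: 4 18-(1H-pyrrol-2-yl)octadecanenitrile
Conditions: NaOMe (0.3 equiv), MeOH/THF 1:1, rt, 3 h
Reagents that add atoms: none
Why: Methoxide-catalysed methanolysis (nucleophilic acyl substitution) of the N-acylpyrrole-type carbamate expels the stabilised pyrrolide, which methanol reprotonates, while the unactivated aliphatic nitrile does not react at rt.

Step 3
Reactants: 4 18-(1H-pyrrol-2-yl)octadecanenitrile
Product: 6 18-(5-formyl-1H-pyrrol-2-yl)octadecanenitrile (the target), via iminium chloride 5 (not isolated)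
Conditions: POCl3 (1.2 equiv), DMF (3 equiv), ClCH2CH2Cl, 0 °C to rt; then aq NaOAc, 70 °C, 30 min
Reagents that add atoms: N,N-dimethylformamide CN(C)C=O; water O
Why: Vilsmeier–Haack formylation, in which the chloroiminium ion attacks the only free α-position (C5) of the 2-alkylpyrrole, its most nucleophilic site, and buffered hydrolysis of iminium 5 releases the aldehyde with the nitrile untouched; no stereocentre is created anywhere in the route.

**Compound list**

1 | oleonitrile, (9Z)-octadec-9-enenitrile | CCCCCCCC/C=C\CCCCCCCC#N | starting material
2 | tert-butyl 2-bromo-1H-pyrrole-1-carboxylate | CC(C)(C)OC(=O)n1cccc1Br | starting material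
3 | tert-butyl 2-(17-cyanoheptadecyl)-1H-pyrrole-1-carboxylate | N#CCCCCCCCCCCCCCCCCCc1cccn1C(=O)OC(C)(C)C | intermediate
4 | 18-(1H-pyrrol-2-yl)octadecanenitrile | N#CCCCCCCCCCCCCCCCCCc1ccc[nH]1 | intermediate
5 | N-{[5-(17-cyanoheptadecyl)-1H-pyrrol-2-yl]methylidene}-N-methylmethanaminium chloride (iminium chloride) | C[N+](C)=Cc1ccc(CCCCCCCCCCCCCCCCCC#N)[nH]1.[Cl-] | intermediate
6 | 18-(5-formyl-1H-pyrrol-2-yl)octadecanenitrile | N#CCCCCCCCCCCCCCCCCCc1ccc(C=O)[nH]1 | target

**Step count and risks**

Total step count: 3. Longest linear sequence: 3 steps (1 or 2 → 3 → 4 → 6).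

The three steps most likely to fail, most risky first:

First, step 1 (the proposed new reaction). The risks are coupling at a secondary carbon (above all at C2 beside the nitrile, where an α-cyanoalkylnickel is stabilised), incomplete migration, and hydrodebromination of 2. The fallback uses known chemistry only, sets out from 2 and comes back to the route at 3. Purchased 11-bromoundec-1-ene (C=CCCCCCCCCCBr) and Mg in THF give undec-10-en-1-ylmagnesium bromide F1. F1 is added at 0 °C to purchased 7-bromoheptanenitrile (N#CCCCCCCBr) in THF/NMP with Li2CuCl4 (3 mol%), a copper-catalysed Grignard–alkyl bromide coupling that outruns addition to the nitrile, to give octadec-17-enenitrile F2. Anti-Markovnikov hydroboration of F2 with 9-BBN (THF, 0 °C to rt) gives 18-(9-borabicyclo[3.3.1]nonan-9-yl)octadecanenitrile F3. B-alkyl Suzuki–Miyaura coupling of F3 with 2 in the same flask (PdCl2(dppf) 5 mol%, aq K3PO4, THF/DMF, 60 °C) gives 3.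

Second, step 3 (late formylation). The risks are acid-promoted oligomerisation of the electron-rich pyrrole 4 and HCl-mediated attack on the nitrile. The fallback puts the formyl group in before the C–C coupling, sets out from 2 and comes back at 6. Carbamate-directed lithiation of 2 at C5 with LiN(iPr)2 (THF, −78 °C) and a DMF quench give tert-butyl 2-bromo-5-formyl-1H-pyrrole-1-carboxylate F4. The borane 18-(9-borabicyclo[3.3.1]nonan-9-yl)octadecanenitrile F3, made as in the first fallback from undec-10-en-1-ylmagnesium bromide F1 through octadec-17-enenitrile F2, is coupled with F4 (PdCl2(dppf) 5 mol%, aq K3PO4, THF/DMF, 50 °C). This gives tert-butyl 2-(17-cyanoheptadecyl)-5-formyl-1H-pyrrole-1-carboxylate F5. Its carbamate, now on an electron-poor 2-formylpyrrole, is cleaved with K2CO3 in MeOH at rt to give 6.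

Third, step 2 (carbamate cleavage). The risks are imidate formation at the nitrile by methoxide and loss of the air- and acid-sensitive pyrrole 4 on isolation. The fallback sets out from 3 and comes back at 4. The nucleophilic cleavage is replaced by a reagent-free thermal extrusion: neat 3 is heated at 180 °C under argon for 30 min. The melt of 4 is cooled, dissolved in ClCH2CH2Cl/DMF and taken straight into step 3 without work-up or isolation.

**Further compounds**

F1 | step 1 | undec-10-en-1-ylmagnesium bromide | C=CCCCCCCCCC[Mg]Br
F2 | step 1 | octadec-17-enenitrile | C=CCCCCCCCCCCCCCCCC#N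
F3 | step 1 | 18-(9-borabicyclo[3.3.1]nonan-9-yl)octadecanenitrile | N#CCCCCCCCCCCCCCCCCCB1C2CCCC1CCC2
F4 | step 3 | tert-butyl 2-bromo-5-formyl-1H-pyrrole-1-carboxylate | CC(C)(C)OC(=O)n1c(Br)ccc1C=O
F5 | step 3 | tert-butyl 2-(17-cyanoheptadecyl)-5-formyl-1H-pyrrole-1-carboxylate | N#CCCCCCCCCCCCCCCCCCc1ccc(C=O)n1C(=O)OC(C)(C)C
F0 | step 2 | none | none
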